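**Plan**

1. Numbering: ring C1 carries the side chain, C3 the free OH, C5 the OMe, C6 the OAc; C1' is the benzylic CH2 and C2' the acetoxy-bearing carbon.
2. The retrosynthesis first removes both acetyl groups and the C6–O bond, since C6 is para to the C3 hydroxyl and can be oxygenated late through the para-quinone.
3. Ring bonds C3–C4 and C5–C6 are cut next. This is possible because the C1 alkyl group, the C3 hydroxyl and the C5 methyl ether of the benzene ring are mutually meta and the two oxygens are already differentiated, which is the pattern a 3-substituted cyclobutenone (C1, C2, C3, C6) and methoxyacetylene (C4, C5) deliver.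
4. The cyclobutenone is cut to dichloroketene and a terminal alkyne, and the alkyne at C1'–C2' to dodecanal and an allenyl metal.
5. Forward, the chain is joined first, then the four-membered ring is built, then the benzene ring (the only ring of the target) closes in the key step, and the C6 oxygen and the acetates follow.
6. The single stereocenter C2' (R) is set in step 1 by the (S)-BINOL–titanium catalyst and is never a reacting center afterwards.

Key step: step 6

Remark on the chemistry: methoxyacetylene is too volatile and labile to count as a stock chemical, so its preparation is included as step 5. TBS means tert-butyldimethylsilyl.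

**Step 1**
Reactants: 1 dodecanal; 2 allenyltributylstannane
Product: 4 (R)-pentadec-1-yn-4-ol, via tributylstannyl ether 3 (not isolated)
Conditions: (S)-BINOL (20 mol %), Ti(OiPr)4 (10 mol %), 4 Å MS, CH2Cl2, −20 °C; aq NaHCO3 work-up
Reagents that add atoms: none
Why: Keck asymmetric propargylation, in which the BINOL–titanium Lewis acid activates the aldehyde and the allenylstannane adds through its CH2 terminus (SE2') to give only the homopropargylic skeleton; the (S)-BINOL ligand should direct attack to the Si face, as in the allylation series with unbranched aldehydes, and so set the (R) carbinol center.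

**Step 2**
Reactants: 4 (R)-pentadec-1-yn-4-ol
Product: 5 tert-butyldimethyl{[(4R)-pentadec-1-yn-4-yl]oxy}silane
Conditions: TBSCl, imidazole, DMF, rt
Reagents that add atoms: tert-butyldimethylsilyl chloride, CC(C)(C)[Si](C)(C)Cl
Why: Standard silylation of a secondary alcohol; the silyl ether survives zinc reductions, heating and buffered oxidation and, unlike an ester, is too poor a leaving group for vinylogous β-elimination from the later cyclobutenone.

**Step 3**
Reactants: 5 tert-butyldimethyl{[(4R)-pentadec-1-yn-4-yl]oxy}silane; 6 trichloroacetyl chloride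
Product: 8 4,4-dichloro-3-[(2R)-2-(tert-butyldimethylsilyloxy)tridecyl]cyclobut-2-en-1-one, via dichloroketene 7 (not isolated)
Conditions: Zn–Cu couple, Et2O–DME, rt, slow addition of 6
Reagents that add atoms: none
Why: (2+2) cycloaddition of dichloroketene, generated by zinc dechlorination of 6, to a terminal alkyne; the ketene carbonyl carbon bonds to the unsubstituted alkyne terminus, so the chain ends up at C3 of the cyclobutenone.

**Step 4**
Reactants: 8 4,4-dichloro-3-[(2R)-2-(tert-butyldimethylsilyloxy)tridecyl]cyclobut-2-en-1-one
Product: 9 3-[(2R)-2-(tert-butyldimethylsilyloxy)tridecyl]cyclobut-2-en-1-one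
Conditions: Zn dust, AcOH, TMEDA, EtOH, 0 °C
Reagents that add atoms: none
Why: Reductive dechlorination of an α,α-dichloro ketone by zinc, buffered with AcOH–TMEDA so that both chlorines are removed without reduction of the enone or migration of the ring double bond.

**Step 5**
Reactants: 10 chloroacetaldehyde dimethyl acetal
Product: 13 methoxyacetylene, via 1-chloro-2-methoxyethene 11 (not isolated), via sodium methoxyacetylide 12 (not isolated)
Conditions: NaNH2 (3 equiv), liq. NH3, −33 °C; then sat. aq NaCl, −70 °C to rt, product distilled into a cold trap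
Reagents that add atoms: none
Why: Double dehydro-elimination (methanol, then HCl) of a β-chloro acetal by NaNH2, the standard preparation of alkoxyacetylenes, with the acetylide salt protecting the product until the aqueous quench.

**Step 6**
Reactants: 9 3-[(2R)-2-(tert-butyldimethylsilyloxy)tridecyl]cyclobut-2-en-1-one; 13 methoxyacetylene
Product: 18 3-[(2R)-2-(tert-butyldimethylsilyloxy)tridecyl]-5-methoxyphenol, via vinylketene 14 (not isolated), via 4-alkenylcyclobutenone 15 (not isolated), via dienylketene 16 (not isolated), via cyclohexadienone 17 (not isolated)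
Conditions: 13 (3 equiv), PhMe, 80 °C, sealed tube; crude product then K2CO3, MeOH, rt
Reagents that add atoms: none
Why: Heating 9 opens the four-membered ring in a four-electron electrocyclic step to vinylketene 14, whose ketene C=C bond adds across methoxyacetylene in a (2+2) cycloaddition to give 15, forming C3–C4 and C5–C6, and 15 then opens to dienylketene 16. The benzene ring closes by six-electron disrotatory electrocyclization of 16, which re-forms the C2–C3 bond lost in the first opening, and dienone 17 tautomerizes to the phenol. This is the Danheiser benzannulation of a cyclobutenone with an alkoxyalkyne, a known reaction type. No stereocenter is created, and C2' is remote from every reacting atom under these neutral thermal conditions. The step needs one regiochemical outcome in the (2+2) addition, and the polarization of the ynol ether secures it: its nucleophilic unsubstituted carbon attacks the electrophilic ketene carbon, which places the OMe meta to the new OH, while the C3 substituent of the cyclobutenone ends meta to both. Methoxyacetylene has no β-hydrogen for retro-ene loss of ketene and so should tolerate 80 °C, and the carbonate–methanol treatment releases any phenol captured as an ester by vinylketene.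

**Step 7**
Reactants: 18 3-[(2R)-2-(tert-butyldimethylsilyloxy)tridecyl]-5-methoxyphenol
Product: 19 2-methoxy-6-[(2R)-2-(tert-butyldimethylsilyloxy)tridecyl]cyclohexa-2,5-diene-1,4-dione
Conditions: (KSO3)2NO (2.5 equiv), KH2PO4, H2O–acetone, rt
Reagents that add atoms: potassium nitrosodisulfonate, [K+].[K+].[O-]S(=O)(=O)N([O])S(=O)(=O)[O-]
Why: Teuber oxidation, in which two equivalents of the nitrosodisulfonate radical convert a phenol with a free para position into the para-quinone; C6 is the only position para to the hydroxyl, and 3-alkyl-5-alkoxyphenols are established substrates.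

**Step 8**
Reactants: 19 2-methoxy-6-[(2R)-2-(tert-butyldimethylsilyloxy)tridecyl]cyclohexa-2,5-diene-1,4-dione
Product: 20 2-methoxy-6-[(2R)-2-(tert-butyldimethylsilyloxy)tridecyl]benzene-1,4-diol
Conditions: Na2S2O4, EtOAc–H2O, rt, under Ar; used directly
Reagents that add atoms: none
Why: Two-electron reduction of a quinone to the hydroquinone by dithionite under neutral biphasic conditions, with nothing else in the molecule reducible.

**Step 9**
Reactants: 20 2-methoxy-6-[(2R)-2-(tert-butyldimethylsilyloxy)tridecyl]benzene-1,4-diol
Product: 21 4-(benzyloxy)-2-methoxy-6-[(2R)-2-(tert-butyldimethylsilyloxy)tridecyl]phenol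
Conditions: BnBr (1.05 equiv), K2CO3 (1.1 equiv), degassed acetone, rt, Ar
Reagents that add atoms: benzyl bromide, BrCc1ccccc1
Why: Williamson etherification under steric control: the C3 hydroxyl has two ring hydrogens as neighbours, whereas the C6 hydroxyl lies between the side chain and the methoxy group to which it is hydrogen-bonded, so with one equivalent of base and halide the unhindered phenoxide should react first.

**Step 10**
Reactants: 21 4-(benzyloxy)-2-methoxy-6-[(2R)-2-(tert-butyldimethylsilyloxy)tridecyl]phenol
Product: 22 4-(benzyloxy)-2-[(2R)-2-hydroxytridecyl]-6-methoxyphenol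
Conditions: 48% aq HF, MeCN, 0 °C to rt
Reagents that add atoms: none
Why: Cleavage of a secondary alkyl silyl ether by aqueous HF, mild enough to leave the aryl benzyl ether, the methyl ether and the carbinol configuration untouched.

**Step 11**
Reactants: 22 4-(benzyloxy)-2-[(2R)-2-hydroxytridecyl]-6-methoxyphenol
Product: 23 4-(benzyloxy)-2-[(2R)-2-acetoxytridecyl]-6-methoxyphenyl acetate
Conditions: Ac2O, pyridine, DMAP (cat.), CH2Cl2, rt
Reagents that add atoms: acetic anhydride, CC(=O)OC(C)=O
Why: DMAP-catalysed acylation, which should acetylate both the secondary alcohol and the hindered C6 phenol with retention at C2'.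

**Step 12**
Reactants: 23 4-(benzyloxy)-2-[(2R)-2-acetoxytridecyl]-6-methoxyphenyl acetate
Product: 24 2-[(2R)-2-acetoxytridecyl]-4-hydroxy-6-methoxyphenyl acetate
Conditions: H2 (1 atm), 10% Pd/C, EtOAc, rt
Reagents that add atoms: none
Why: Hydrogenolysis of an aryl benzyl ether over palladium on carbon under neutral conditions, which should leave both acetates in place and cannot touch the homobenzylic stereocenter.

**Compound list**

1 | dodecanal | CCCCCCCCCCCC=O | starting material
2 | allenyltributylstannane (tributyl(propa-1,2-dien-1-yl)stannane) | C=C=C[Sn](CCCC)(CCCC)CCCC | starting material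
3 | tributyl{[(4R)-pentadec-1-yn-4-yl]oxy}stannane | CCCCCCCCCCC[C@H](CC#C)O[Sn](CCCC)(CCCC)CCCC | intermediate
4 | (R)-pentadec-1-yn-4-ol | CCCCCCCCCCC[C@H](CC#C)O | intermediate
5 | tert-butyldimethyl{[(4R)-pentadec-1-yn-4-yl]oxy}silane | CCCCCCCCCCC[C@H](CC#C)O[Si](C)(C)C(C)(C)C | intermediate
6 | trichloroacetyl chloride | ClC(Cl)(Cl)C(Cl)=O | starting material
7 | dichloroketene | ClC(Cl)=C=O | intermediate
8 | 4,4-dichloro-3-[(2R)-2-(tert-butyldimethylsilyloxy)tridecyl]cyclobut-2-en-1-one | CCCCCCCCCCC[C@H](CC1=CC(=O)C1(Cl)Cl)O[Si](C)(C)C(C)(C)C | intermediate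
9 | 3-[(2R)-2-(tert-butyldimethylsilyloxy)tridecyl]cyclobut-2-en-1-one | CCCCCCCCCCC[C@H](CC1=CC(=O)C1)O[Si](C)(C)C(C)(C)C | intermediate
10 | chloroacetaldehyde dimethyl acetal (2-chloro-1,1-dimethoxyethane) | COC(CCl)OC | starting material
11 | 1-chloro-2-methoxyethene | COC=CCl | intermediate
12 | sodium methoxyacetylide | [Na+].[C-]#COC | intermediate
13 | methoxyacetylene | COC#C | intermediate
14 | (5R)-5-(tert-butyldimethylsilyloxy)-3-methylidenehexadec-1-en-1-one | CCCCCCCCCCC[C@H](CC(=C)C=C=O)O[Si](C)(C)C(C)(C)C | intermediate
15 | 3-methoxy-4-[(4R)-4-(tert-butyldimethylsilyloxy)pentadec-1-en-2-yl]cyclobut-2-en-1-one (both configurations at ring C4) | CCCCCCCCCCC[C@H](CC(=C)C1C(=O)C=C1OC)O[Si](C)(C)C(C)(C)C | intermediate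
16 | (3E,7R)-7-(tert-butyldimethylsilyloxy)-3-methoxy-5-methylideneoctadeca-1,3-dien-1-one | CCCCCCCCCCC[C@H](CC(=C)/C=C(OC)\C=C=O)O[Si](C)(C)C(C)(C)C | intermediate
17 | 3-methoxy-5-[(2R)-2-(tert-butyldimethylsilyloxy)tridecyl]cyclohexa-2,4-dien-1-one | CCCCCCCCCCC[C@H](CC1=CC(OC)=CC(=O)C1)O[Si](C)(C)C(C)(C)C | intermediate
18 | 3-[(2R)-2-(tert-butyldimethylsilyloxy)tridecyl]-5-methoxyphenol | CCCCCCCCCCC[C@H](Cc1cc(O)cc(OC)c1)O[Si](C)(C)C(C)(C)C | intermediate
19 | 2-methoxy-6-[(2R)-2-(tert-butyldimethylsilyloxy)tridecyl]cyclohexa-2,5-diene-1,4-dione | CCCCCCCCCCC[C@H](CC1=CC(=O)C=C(OC)C1=O)O[Si](C)(C)C(C)(C)C | intermediate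
20 | 2-methoxy-6-[(2R)-2-(tert-butyldimethylsilyloxy)tridecyl]benzene-1,4-diol | CCCCCCCCCCC[C@H](Cc1cc(O)cc(OC)c1O)O[Si](C)(C)C(C)(C)C | intermediate
21 | 4-(benzyloxy)-2-methoxy-6-[(2R)-2-(tert-butyldimethylsilyloxy)tridecyl]phenol | CCCCCCCCCCC[C@H](Cc1cc(OCc2ccccc2)cc(OC)c1O)O[Si](C)(C)C(C)(C)C | intermediate
22 | 4-(benzyloxy)-2-[(2R)-2-hydroxytridecyl]-6-methoxyphenol | CCCCCCCCCCC[C@H](Cc1cc(OCc2ccccc2)cc(OC)c1O)O | intermediate
23 | 4-(benzyloxy)-2-[(2R)-2-acetoxytridecyl]-6-methoxyphenyl acetate | CCCCCCCCCCC[C@H](Cc1cc(OCc2ccccc2)cc(OC)c1OC(C)=O)OC(C)=O | intermediate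
24 | 2-[(2R)-2-acetoxytridecyl]-4-hydroxy-6-methoxyphenyl acetate | CCCCCCCCCCC[C@H](Cc1cc(O)cc(OC)c1OC(C)=O)OC(C)=O | target

**Step count**

Total: 12 steps. Longest linear sequence: 11 steps (steps 1–4 and 6–12 from dodecanal); step 5 is a one-step side branch.

**Steps most likely to fail**

Step 6. The low-boiling alkoxyalkyne may escape or oligomerize before it intercepts the vinylketene, which then dimerizes or acylates the product phenol. The fallback sets out from 9 and changes the alkyne partner and the order of ether formation. The same annulation is run in toluene at 80 °C with the non-volatile (triisopropylsilyloxy)ethyne F1, made by O-silylation of lithium ethynolate with iPr3SiCl. It should give 3-[(2R)-2-(tert-butyldimethylsilyloxy)tridecyl]-5-(triisopropylsilyloxy)phenol F2. Because C3 and C5 are equivalent with respect to the C1 alkyl group, it does not matter which oxygen is methylated. Methylation of the free hydroxyl (MeI, K2CO3, acetone) should give 1-[(2R)-2-(tert-butyldimethylsilyloxy)tridecyl]-3-methoxy-5-(triisopropylsilyloxy)benzene F3. Selective cleavage of the aryl silyl ether (Bu4NF, 1 equiv, THF, 0 °C), which should be much faster than that of the secondary alkyl silyl ether, returns to the route at 18.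

Step 9. Discrimination between the two phenolic hydroxyls may be incomplete, with over-alkylation and air re-oxidation of the hydroquinone under basic conditions. The fallback sets out from 20 and replaces alkylation by silylation with a much bulkier electrophile. Treatment with iPr3SiCl and imidazole in DMF at 0 °C should give 2-methoxy-6-[(2R)-2-(tert-butyldimethylsilyloxy)tridecyl]-4-(triisopropylsilyloxy)phenol F4. Acid methanolysis (camphorsulfonic acid, MeOH, rt) should remove the alkyl silyl ether but not the aryl one, giving 2-[(2R)-2-hydroxytridecyl]-6-methoxy-4-(triisopropylsilyloxy)phenol F5. Acetylation (Ac2O, pyridine, DMAP) should give 2-[(2R)-2-acetoxytridecyl]-6-methoxy-4-(triisopropylsilyloxy)phenyl acetate F6. Buffered fluoride (Bu4NF, AcOH, THF, 0 °C) then returns to the route at target 24.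

Step 1. Enantiofacial discrimination may be insufficient with an unbranched aldehyde, and turnover of the titanium catalyst may be slow. The fallback sets out from 1 and takes the stereocenter from a resolved epoxide. Corey–Chaykovsky methylenation (Me3SI, NaH, DMSO–THF) should give racemic 2-undecyloxirane F7. Jacobsen hydrolytic kinetic resolution uses the (R,R)-(salen)Co(OAc) catalyst (the acetate of trivalent cobalt with (R,R)-N,N'-bis(3,5-di-tert-butylsalicylidene)cyclohexane-1,2-diamine) and 0.55 equiv H2O. It should hydrolyze the (S)-epoxide and leave (R)-2-undecyloxirane F8. Opening at the terminal carbon with lithium acetylide–ethylenediamine complex in DMSO does not touch the stereocenter and returns to the route at 4.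

**Further compounds**

F1 | step 6 | (triisopropylsilyloxy)ethyne | C#CO[Si](C(C)C)(C(C)C)C(C)C
F2 | step 6 | 3-[(2R)-2-(tert-butyldimethylsilyloxy)tridecyl]-5-(triisopropylsilyloxy)phenol | CCCCCCCCCCC[C@H](Cc1cc(O)cc(O[Si](C(C)C)(C(C)C)C(C)C)c1)O[Si](C)(C)C(C)(C)C
F3 | step 6 | 1-[(2R)-2-(tert-butyldimethylsilyloxy)tridecyl]-3-methoxy-5-(triisopropylsilyloxy)benzene | CCCCCCCCCCC[C@H](Cc1cc(OC)cc(O[Si](C(C)C)(C(C)C)C(C)C)c1)O[Si](C)(C)C(C)(C)C
F4 | step 9 | 2-methoxy-6-[(2R)-2-(tert-butyldimethylsilyloxy)tridecyl]-4-(triisopropylsilyloxy)phenol | CCCCCCCCCCC[C@H](Cc1cc(O[Si](C(C)C)(C(C)C)C(C)C)cc(OC)c1O)O[Si](C)(C)C(C)(C)C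
F5 | step 9 | 2-[(2R)-2-hydroxytridecyl]-6-methoxy-4-(triisopropylsilyloxy)phenol | CCCCCCCCCCC[C@H](Cc1cc(O[Si](C(C)C)(C(C)C)C(C)C)cc(OC)c1O)O
F6 | step 9 | 2-[(2R)-2-acetoxytridecyl]-6-methoxy-4-(triisopropylsilyloxy)phenyl acetate | CCCCCCCCCCC[C@H](Cc1cc(O[Si](C(C)C)(C(C)C)C(C)C)cc(OC)c1OC(C)=O)OC(C)=O
F7 | step 1 | racemic 2-undecyloxirane | CCCCCCCCCCCC1CO1
F8 | step 1 | (R)-2-undecyloxirane | CCCCCCCCCCC[C@@H]1CO1
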